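Agrimol B is cut at both methylene bridges into a central (S)-2-methylbutanoylphloroglucinol (ring B) and two identical outer units (rings A and C). The route builds each outer ring from acyclic parts. It exploits the contiguous C(butanoyl)–C(OMe)–C(CH3) triad of rings A and C, where the methoxy carbon sits between the acyl and C-methyl carbons and the only ring C–H lies between two hydroxyls. One [4+2] cycloaddition with loss of methanol joins a 2-methyl-3-silyloxy ketene dimethyl acetal diene to a tert-butoxy-substituted hexynone and sets the whole substitution pattern. The resulting phenol is then aminomethylated and coupled twice with ring B.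

Key step: step 7

Remark: 3 and 14 are racemic and 11 is one alkene isomer, but these elements disappear in the same or the next step. The only stereocentre of the target is bought with 21 in enantiopure form.

Step 1
Reactants: 1 1,1-dichloropropene; 2 acetyl chloride
Product: 4 4,4-dichloro-3-methylbut-3-en-2-one, via 4,4,4-trichloro-3-methylbutan-2-one 3 (not isolated)
Conditions: AlCl3, CH2Cl2, 0 to 25 °C; ice/aq HCl; then steam distillation (−HCl)
Reagents that add atoms: none
Why: Friedel–Crafts-type acylation of a chloroalkene: the acylium ion should attack the CH carbon so that the cation sits on the carbon bearing both chlorines, chloride capture gives 3, and loss of HCl gives the conjugated dichlorovinyl ketone, as is established for the lower homologue from 1,1-dichloroethene.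

Step 2
Reactants: 4 4,4-dichloro-3-methylbut-3-en-2-one
Product: 5 4,4-dimethoxy-3-methylbut-3-en-2-one
Conditions: NaOMe (2.2 equiv), MeOH, 0 to 25 °C
Reagents that add atoms: sodium methoxide, C[O-].[Na+]
Why: Two successive addition–elimination (vinylic substitution) events at the β-carbon of the dichloroenone should replace both chlorides by methoxide and give the acyl ketene acetal without touching the ketone.

Step 3
Reactants: 5 4,4-dimethoxy-3-methylbut-3-en-2-one
Product: 6 1,1-dimethoxy-2-methyl-3-(trimethylsilyloxy)buta-1,3-diene
Conditions: TMSOTf, Et3N, Et2O, 0 °C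
Reagents that add atoms: trimethylsilyl trifluoromethanesulfonate, C[Si](C)(C)OS(=O)(=O)C(F)(F)F
Why: Silyl enol ether formation by soft enolisation; the acetyl CH3 is the only enolisable position of 5, so a single diene should form.

Step 4
Reactants: 7 butanoyl chloride
Product: 8 N-methoxy-N-methylbutanamide
Conditions: MeNHOMe·HCl, pyridine, CH2Cl2, 0 to 25 °C
Reagents that add atoms: N,O-dimethylhydroxylamine hydrochloride, CNOC.Cl
Why: N-Acylation of the hydroxylamine by the acid chloride (Weinreb amide formation) is routine.

Step 5
Reactants: 9 trichloroethylene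
Product: 11 (E)-1-tert-butoxy-1,2-dichloroethene, via dichloroacetylene 10 (not isolated)
Conditions: KOtBu, THF, −20 to 25 °C, N2
Reagents that add atoms: potassium tert-butoxide, CC(C)(C)[O-].[K+]
Why: tert-Butoxide should dehydrochlorinate 9 to dichloroacetylene and then add across it in anti fashion (nucleophilic addition to a haloalkyne), giving the E-dichloroenol ether, whose geometry is irrelevant later.

Step 6
Reactants: 11 (E)-1-tert-butoxy-1,2-dichloroethene; 8 N-methoxy-N-methylbutanamide
Product: 15 1-tert-butoxyhex-1-yn-3-one, via 1-tert-butoxy-2-chloroethyne 12 (not isolated), via lithium tert-butoxyacetylide 13 (not isolated), via lithium hemiaminal adduct 14 (not isolated)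
Conditions: n-BuLi (2.1 equiv), THF, −78 to −40 °C; then 8, −78 to −20 °C; pH 7 phosphate buffer, −20 °C; kept at or below 0 °C
Reagents that add atoms: none
Why: One equivalent of n-BuLi should effect dehydrochlorination to 12 and a second one chlorine–lithium exchange to acetylide 13, and the Weinreb ketone synthesis then stops at chelate 14, so that the sensitive ynone appears only on neutral quench in the cold.

Step 7
Reactants: 6 1,1-dimethoxy-2-methyl-3-(trimethylsilyloxy)buta-1,3-diene; 15 1-tert-butoxyhex-1-yn-3-one
Product: 18 1-(6-tert-butoxy-4-hydroxy-2-methoxy-3-methylphenyl)butan-1-one, via dimethoxycyclohexadiene cycloadduct 16 (not isolated), via aryl trimethylsilyl ether 17 (not isolated)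
Conditions: 6 (1.5 equiv), toluene (2 M), 0 to 25 °C, dark; then PPTS (cat.), MeOH, 0 °C
Reagents that add atoms: none
Why: This is a normal-electron-demand Diels–Alder reaction of a 1,1-dialkoxy-3-silyloxydiene with an acetylenic ketone followed by aromatisation, and its closest known relative is the resorcinol monoether synthesis from such dienes and alkynyl ketones or esters. The outer ring is closed by an intermolecular [4+2] cycloaddition, either concerted and asynchronous or as a Michael addition of the diene CH2 terminus followed by closure of the allenolate onto the dioxocarbenium carbon, and both paths form the same two bonds, C(OMe)2–C(acyl) and C(OtBu)–CH2. Adduct 16 should then ionise one acetal methoxy group and lose a proton from the ring CH2 to give aryl silyl ether 17, which methanol cleaves to phenol 18. No stereocentre is formed. The step needs a single orientation, and this is secured by matched polarisation: the CH2 terminus of 6, activated by the silyloxy group and vinylogously by the ketene acetal, bonds to the ynone carbon β to the carbonyl (the tert-butoxy carbon), so the ketene-acetal carbon ends up next to the butanoyl carbon and the diene methyl lands between OMe and OH. Working at or below 25 °C and without Lewis acid should keep the tert-butyl ynol ether from retro-ene loss of isobutene.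

Step 8
Reactants: 18 1-(6-tert-butoxy-4-hydroxy-2-methoxy-3-methylphenyl)butan-1-one
Product: 19 1-(4,6-dihydroxy-2-methoxy-3-methylphenyl)butan-1-one
Conditions: CF3CO2H, CH2Cl2, 0 °C
Reagents that add atoms: none
Why: Acid-mediated cleavage of an aryl tert-butyl ether by loss of isobutene (E1) should leave the methyl ether and the ketone untouched, and the one free ring carbon, flanked by two oxygen-bearing carbons, is slow to be tert-butylated.

Step 9
Reactants: 19 1-(4,6-dihydroxy-2-methoxy-3-methylphenyl)butan-1-one
Product: 20 1-[3-[(dimethylamino)methyl]-2,4-dihydroxy-6-methoxy-5-methylphenyl]butan-1-one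
Conditions: CH2(NMe2)2 (1.5 equiv), THF, 0 to 25 °C
Reagents that add atoms: bis(dimethylamino)methane, CN(C)CN(C)C
Why: Phenol Mannich reaction: the aminal delivers the iminium ion to the single unsubstituted ring carbon, which is ortho to both hydroxyls and far more nucleophilic than the ketone α-carbon, and the excess of aminal keeps the product from alkylating unreacted 19.

Step 10
Reactants: 21 (S)-2-methylbutanoic acid
Product: 22 (S)-2-methylbutanoyl chloride
Conditions: (COCl)2, DMF (cat.), CH2Cl2, 0 to 25 °C
Reagents that add atoms: oxalyl chloride, ClC(=O)C(Cl)=O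
Why: DMF-catalysed acid chloride formation runs without base, so no ketene can form and the α-stereocentre of 21 should be retained.

Step 11
Reactants: 22 (S)-2-methylbutanoyl chloride; 23 phloroglucinol
Product: 24 (2S)-2-methyl-1-(2,4,6-trihydroxyphenyl)butan-1-one
Conditions: AlCl3 (4 equiv), CH2Cl2–MeNO2, 0 to 25 °C; ice/1 M HCl
Reagents that add atoms: none
Why: Friedel–Crafts C-acylation of phloroglucinol, where the first acyl group deactivates the ring against a second; the (S) centre comes unchanged from 21 because the hindered, chelated aryl ketone enolises slowly at or below 25 °C.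

Step 12
Reactants: 20 1-[3-[(dimethylamino)methyl]-2,4-dihydroxy-6-methoxy-5-methylphenyl]butan-1-one (2.1 equiv); 24 (2S)-2-methyl-1-(2,4,6-trihydroxyphenyl)butan-1-one
Product: 27 agrimol B, via ortho-quinone methide 25 (not isolated), via singly bridged diarylmethane 26 (not isolated)
Conditions: 1,4-dioxane, 80 °C, argon sweep
Reagents that add atoms: none
Why: Thermal loss of dimethylamine from the phenolic Mannich base gives ortho-quinone methide 25, which is trapped in a Michael-type C-alkylation first by 24 and then by 26 at their free ring carbons; no bond to the stereocentre is touched, so agrimol B should keep the (S) configuration.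

Compound list
1 | 1,1-dichloropropene | CC=C(Cl)Cl | starting material
2 | acetyl chloride | CC(Cl)=O | starting material
3 | 4,4,4-trichloro-3-methylbutan-2-one (racemic) | CC(=O)C(C)C(Cl)(Cl)Cl | intermediate
4 | 4,4-dichloro-3-methylbut-3-en-2-one | CC(=O)C(C)=C(Cl)Cl | intermediate
5 | 4,4-dimethoxy-3-methylbut-3-en-2-one | CC(=O)C(C)=C(OC)OC | intermediate
6 | 1,1-dimethoxy-2-methyl-3-(trimethylsilyloxy)buta-1,3-diene | COC(OC)=C(C)C(=C)O[Si](C)(C)C | intermediate
7 | butanoyl chloride | CCCC(Cl)=O | starting material
8 | N-methoxy-N-methylbutanamide | CCCC(=O)N(C)OC | intermediate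
9 | trichloroethylene | ClC=C(Cl)Cl | starting material
10 | dichloroacetylene | ClC#CCl | intermediate
11 | (E)-1-tert-butoxy-1,2-dichloroethene | Cl/C=C(/Cl)OC(C)(C)C | intermediate
12 | 1-tert-butoxy-2-chloroethyne | ClC#COC(C)(C)C | intermediate
13 | lithium tert-butoxyacetylide | [Li+].[C-]#COC(C)(C)C | intermediate
14 | lithium 1-tert-butoxy-3-[methoxy(methyl)amino]hex-1-yn-3-olate (racemic) | [Li+].CCCC([O-])(C#COC(C)(C)C)N(C)OC | intermediate
15 | 1-tert-butoxyhex-1-yn-3-one | CCCC(=O)C#COC(C)(C)C | intermediate
16 | 1-[2-tert-butoxy-6,6-dimethoxy-5-methyl-4-(trimethylsilyloxy)cyclohexa-1,4-dien-1-yl]butan-1-one | CCCC(=O)C1=C(OC(C)(C)C)CC(O[Si](C)(C)C)=C(C)C1(OC)OC | intermediate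
17 | 1-[6-tert-butoxy-2-methoxy-3-methyl-4-(trimethylsilyloxy)phenyl]butan-1-one | CCCC(=O)c1c(OC(C)(C)C)cc(O[Si](C)(C)C)c(C)c1OC | intermediate
18 | 1-(6-tert-butoxy-4-hydroxy-2-methoxy-3-methylphenyl)butan-1-one | CCCC(=O)c1c(OC(C)(C)C)cc(O)c(C)c1OC | intermediate
19 | 1-(4,6-dihydroxy-2-methoxy-3-methylphenyl)butan-1-one | CCCC(=O)c1c(O)cc(O)c(C)c1OC | intermediate
20 | 1-[3-[(dimethylamino)methyl]-2,4-dihydroxy-6-methoxy-5-methylphenyl]butan-1-one | CCCC(=O)c1c(O)c(CN(C)C)c(O)c(C)c1OC | intermediate
21 | (S)-2-methylbutanoic acid | OC(=O)[C@@H](C)CC | starting material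
22 | (S)-2-methylbutanoyl chloride | ClC(=O)[C@@H](C)CC | intermediate
23 | phloroglucinol (benzene-1,3,5-triol) | Oc1cc(O)cc(O)c1 | starting material
24 | (2S)-2-methyl-1-(2,4,6-trihydroxyphenyl)butan-1-one | O=C([C@@H](C)CC)c1c(O)cc(O)cc1O | intermediate
25 | 4-butanoyl-5-hydroxy-3-methoxy-2-methyl-6-methylidenecyclohexa-2,4-dien-1-one | CCCC(=O)C1=C(O)C(=C)C(=O)C(C)=C1OC | intermediate
26 | (2S)-1-[3-(3-butanoyl-2,6-dihydroxy-4-methoxy-5-methylbenzyl)-2,4,6-trihydroxyphenyl]-2-methylbutan-1-one | CCCC(=O)c1c(O)c(Cc2c(O)cc(O)c(C(=O)[C@@H](C)CC)c2O)c(O)c(C)c1OC | intermediate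
27 | agrimol B, (2S)-1-[3,5-bis(3-butanoyl-2,6-dihydroxy-4-methoxy-5-methylbenzyl)-2,4,6-trihydroxyphenyl]-2-methylbutan-1-one | CCCC(=O)c1c(O)c(Cc2c(O)c(Cc3c(O)c(C)c(OC)c(C(=O)CCC)c3O)c(O)c(C(=O)[C@@H](C)CC)c2O)c(O)c(C)c1OC | target

Total step count: 12.
Longest linear sequence: 7 steps (steps 1, 2, 3, 7, 8, 9, 12).

Steps most likely to fail

1. Step 7. The push–pull ynone is a weaker dienophile than a simple acetylenic ketone. The cycloaddition may therefore be slow enough that retro-ene loss of isobutene from the ynol ether, hydrolysis of the diene, or addition of the diene to the carbonyl group competes. The fallback sets out from butanoyl chloride 7 and comes back at 19 without any cycloaddition. Commercial 2-methylbenzene-1,3,5-triol (Cc1c(O)cc(O)cc1O) would be C-acylated with 7 (AlCl3, CH2Cl2–MeNO2) to give 1-(2,4,6-trihydroxy-3-methylphenyl)butan-1-one F1. MOMCl and iPr2NEt (2.1 equiv, CH2Cl2, 0 °C) should cap the para hydroxyl and the less hindered of the two chelated ortho hydroxyls, giving 1-[2-hydroxy-4,6-bis(methoxymethoxy)-3-methylphenyl]butan-1-one F2, with the hydroxyl between acyl and methyl left free. This site selection is steric only, so an isomer may have to be removed. MeI and K2CO3 in DMF would then methylate the remaining hydroxyl to give 1-[2-methoxy-4,6-bis(methoxymethoxy)-3-methylphenyl]butan-1-one F3, and HCl in MeOH would remove both acetals to give 19.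

2. Step 12. Amine loss from 20 may need a temperature at which the quinone methide reacts with itself, the second alkylation stays incomplete, or the methylene bridges already formed redistribute between rings. The fallback sets out from 20 and comes back at 27 with a charged leaving group, so that the quinone methide is released by base in the cold. MeI in acetone at 0 °C would quaternise the amine to give (3-butanoyl-2,6-dihydroxy-4-methoxy-5-methylphenyl)-N,N,N-trimethylmethanaminium iodide F4. Two equivalents of this salt would then be added slowly to 24 and NaHCO3 in aqueous MeCN at 0 to 25 °C, where 1,4-elimination of trimethylamine and C-alkylation should give 27.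

3. Step 11. The stereocentre may erode through acid-promoted enolisation of the aluminium-bound ketone or through ketene formation from the acylium ion, and over-acylation is possible. The fallback sets out from 22 and 23 and comes back at 24 without a Lewis acid. Phloroglucinol 23 would be converted with MOMCl and iPr2NEt into 1,3,5-tris(methoxymethoxy)benzene F5. Acid chloride 22 with MeNHOMe·HCl and pyridine would give (2S)-N-methoxy-N,2-dimethylbutanamide F6. Directed ortho-lithiation of the tris-acetal (n-BuLi, THF, 0 °C) and addition of the aryllithium to this Weinreb amide at −78 °C should give (2S)-2-methyl-1-[2,4,6-tris(methoxymethoxy)phenyl]butan-1-one F7. Brief treatment with HCl in MeOH at 0 to 25 °C would then release 24.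

Further compounds
F1 | step 7 | 1-(2,4,6-trihydroxy-3-methylphenyl)butan-1-one | CCCC(=O)c1c(O)cc(O)c(C)c1O
F2 | step 7 | 1-[2-hydroxy-4,6-bis(methoxymethoxy)-3-methylphenyl]butan-1-one | CCCC(=O)c1c(OCOC)cc(OCOC)c(C)c1O
F3 | step 7 | 1-[2-methoxy-4,6-bis(methoxymethoxy)-3-methylphenyl]butan-1-one | CCCC(=O)c1c(OCOC)cc(OCOC)c(C)c1OC
F4 | step 12 | (3-butanoyl-2,6-dihydroxy-4-methoxy-5-methylphenyl)-N,N,N-trimethylmethanaminium iodide | CCCC(=O)c1c(O)c(C[N+](C)(C)C)c(O)c(C)c1OC.[I-]
F5 | step 11 | 1,3,5-tris(methoxymethoxy)benzene | COCOc1cc(OCOC)cc(OCOC)c1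
F6 | step 11 | (2S)-N-methoxy-N,2-dimethylbutanamide | CON(C)C(=O)[C@@H](C)CC
F7 | step 11 | (2S)-2-methyl-1-[2,4,6-tris(methoxymethoxy)phenyl]butan-1-one | COCOc1cc(OCOC)c(C(=O)[C@@H](C)CC)c(OCOC)c1
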